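## Retrosynthetic overview

1. The butenolide is formed last, by global desilylation and lactonization of the (Z)-γ-silyloxy enoate 20, which comes from an Ando Z-selective HWE of the (R)-α-silyloxy aldehyde 16 with the α-homoprenyl phosphonate 19.
2. Lactone C5 (R) and the adjacent CH2–CH(O) bond come from an Evans/Crimmins glycolate alkylation of imide 13 with the (E)-allylic bromide 10.
3. The chromene pyran ring is formed first, by ring-closing metathesis of the o-vinylphenyl tertiary allylic ether 8.
4. The quaternary chromene C2 (S) comes from a Pd-catalysed asymmetric allylic O-alkylation (Trost AAA) of vinylphenol 4 with the geraniol-derived carbonate 7; the (E)-trisubstituted alkene is carried intact from geraniol after SeO2 oxidation.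
5. Ring order: purchased arene → 2H-pyran (step 7) → butenolide (step 15).

Assumption 1: read from the SMILES, the target is (S) at chromene C2 and (R) at lactone C5.
Assumption 2: in step 6 the Trost ligand enantiomer is chosen to give the (S)-ether with the (E)-carbonate.
Assumption 3: acid 12 is purchased.

## Route

**Step 1**
Reactants: 1, 2-methylbenzene-1,4-diol
Product: 2, 2-methyl-4-[(triisopropylsilyl)oxy]phenol
Conditions: TIPSCl (1.0 equiv), imidazole, DMF, 0 °C → rt
Reagents that add atoms: TIPSCl, CC(C)[Si](Cl)(C(C)C)C(C)C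
Why: Selective monosilylation; the bulky silyl chloride goes to the OH with no ortho substituent, leaving the OH next to the methyl free.

**Step 2**
Reactants: 2
Product: 3, 2-hydroxy-3-methyl-5-[(triisopropylsilyl)oxy]benzaldehyde
Conditions: (CH2O)n, MgCl2, Et3N, MeCN, reflux
Reagents that add atoms: paraformaldehyde, C=O
Why: Casnati–Skattebøl Mg-phenoxide-directed ortho-formylation; only one ortho position is free.

**Step 3**
Reactants: 3
Product: 4, 2-ethenyl-6-methyl-4-[(triisopropylsilyl)oxy]phenol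
Conditions: Ph3PCH3Br, KOtBu (2.5 equiv each), THF, 0 °C → rt
Reagents that add atoms: methyltriphenylphosphonium bromide, C[P+](c1ccccc1)(c1ccccc1)c1ccccc1.[Br-]
Why: Wittig methylenation of the salicylaldehyde (excess ylide covers the phenoxide) gives the styrene needed for RCM.

**Step 4**
Reactants: 5, geraniol
Product: 6, geranyl methyl carbonate
Conditions: ClCO2Me, pyridine, CH2Cl2, 0 °C
Reagents that add atoms: methyl chloroformate, COC(=O)Cl
Why: O-acylation to the allylic carbonate, the ionizable group for Pd(0).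

**Step 5**
Reactants: 6
Product: 7, (2E,6E)-8-hydroxy-3,7-dimethylocta-2,6-dien-1-yl methyl carbonate
Conditions: SeO2 (cat.), t-BuOOH, salicylic acid (cat.), CH2Cl2, rt; separate from minor enal
Reagents that add atoms: SeO2, O=[Se]=O, with t-BuOOH, CC(C)(C)OO (adds one O)
Why: Sharpless SeO2/TBHP allylic oxidation (ene then [2,3]) is E-selective at the terminal methyl of the distal olefin, because the 2,3-olefin is deactivated by the allylic carbonate.

**Step 6**
Reactants: 4 and 7
Product: 8, (2E,6S)-6-{2-ethenyl-6-methyl-4-[(triisopropylsilyl)oxy]phenoxy}-2,6-dimethylocta-2,7-dien-1-ol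
Conditions: Pd2(dba)3·CHCl3 (2 mol %), DACH-phenyl Trost ligand (6 mol %, the enantiomer that delivers 6S), CH2Cl2, rt; stop at full conversion
Reagents that add atoms: none
Why: Trost asymmetric allylic O-alkylation; the phenol attacks the more substituted terminus of the chiral π-allyl-Pd complex to give the branched tertiary ether, and ligand control sets C6 (S), the future chromene C2.

**Step 7**
Reactants: 8
Product: 9, (2E)-5-{(2S)-2,8-dimethyl-6-[(triisopropylsilyl)oxy]-2H-chromen-2-yl}-2-methylpent-2-en-1-ol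
Conditions: Grubbs II (3–5 mol %), CH2Cl2 (5 mM), 40 °C
Reagents that add atoms: none
Why: Ring-closing metathesis; Ru loads on the styrene and closes onto the hindered vinyl group to form the six-membered ring (ethylene lost), the trisubstituted alkene is a poor partner, and the stereocentre is untouched.

**Step 8**
Reactants: 9
Product: 10, (2S)-2-[(3E)-5-bromo-4-methylpent-3-en-1-yl]-2,8-dimethyl-6-[(triisopropylsilyl)oxy]-2H-chromene
Conditions: MsCl, Et3N, THF, −40 °C; then LiBr, 0 °C; use crude
Reagents that add atoms: LiBr, [Li+].[Br-]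
Why: Mesylation and SN2 displacement at the primary allylic carbon under non-acidic conditions keeps the E-olefin and the chromene intact.

**Step 9**
Reactants: 11, (S)-4-benzyl-1,3-oxazolidin-2-one, and 12, 2-[(tert-butyldimethylsilyl)oxy]acetic acid
Product: 13, (S)-4-benzyl-3-{2-[(tert-butyldimethylsilyl)oxy]acetyl}-1,3-oxazolidin-2-one
Conditions: 12, PivCl, Et3N, THF, −20 → 0 °C; then 11, LiCl, rt
Reagents that add atoms: none
Why: N-acylation of the auxiliary through the mixed pivalic anhydride.

**Step 10**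
Reactants: 10 and 13 (2 equiv)
Product: 14, (4S)-4-benzyl-3-[(2R,4E)-2-[(tert-butyldimethylsilyl)oxy]-7-{(2S)-2,8-dimethyl-6-[(triisopropylsilyl)oxy]-2H-chromen-2-yl}-4-methylhept-4-enoyl]-1,3-oxazolidin-2-one
Conditions: 13, NaHMDS, THF, −78 °C; then 10, Bu4NI (cat.), −78 → −40 °C
Reagents that add atoms: none
Why: Evans/Crimmins asymmetric glycolate alkylation; the chelated Z-sodium enolate is alkylated anti to the benzyl group, which sets C2 as (R), the future lactone C5.

**Step 11**
Reactants: 14
Product: 15, (2R,4E)-2-[(tert-butyldimethylsilyl)oxy]-7-{(2S)-2,8-dimethyl-6-[(triisopropylsilyl)oxy]-2H-chromen-2-yl}-4-methylhept-4-en-1-ol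
Conditions: LiBH4, MeOH (1.1 equiv), Et2O, 0 °C
Reagents that add atoms: none
Why: Reductive removal of the auxiliary to the primary alcohol without epimerization; nothing else in the molecule is reducible.

**Step 12**
Reactants: 15
Product: 16, (2R,4E)-2-[(tert-butyldimethylsilyl)oxy]-7-{(2S)-2,8-dimethyl-6-[(triisopropylsilyl)oxy]-2H-chromen-2-yl}-4-methylhept-4-enal
Conditions: Dess–Martin periodinane, NaHCO3, CH2Cl2, 0 °C → rt; use at once
Reagents that add atoms: none
Why: Buffered Dess–Martin oxidation gives the α-silyloxy aldehyde without epimerization and leaves the alkenes and chromene alone.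

**Step 13**
Reactants: 17, ethyl 2-(diphenoxyphosphoryl)acetate, and 18, 5-bromo-2-methylpent-2-ene
Product: 19, ethyl 2-(diphenoxyphosphoryl)-6-methylhept-5-enoate
Conditions: NaH, DMSO, rt; then 18, NaI (cat.), 50 °C
Reagents that add atoms: none
Why: C-alkylation of the phosphonoacetate anion installs the homoprenyl group on the future lactone α-carbon.

**Step 14**
Reactants: 16 and 19
Product: 20, ethyl (2Z,4R,6E)-4-[(tert-butyldimethylsilyl)oxy]-9-{(2S)-2,8-dimethyl-6-[(triisopropylsilyl)oxy]-2H-chromen-2-yl}-6-methyl-2-(4-methylpent-3-en-1-yl)nona-2,6-dienoate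
Conditions: 19, NaH, THF, 0 °C; then 16, −78 → 0 °C
Reagents that add atoms: none
Why: Ando Z-selective Horner–Wadsworth–Emmons olefination (diaryl phosphonate) places the ester cis to the C4 oxygen; any E-isomer cannot lactonize and is removed later.

**Step 15**
Reactants: 20
Product: 21, tuberatolide B, (5R)-5-{(2E)-5-[(2S)-6-hydroxy-2,8-dimethyl-2H-chromen-2-yl]-2-methylpent-2-en-1-yl}-3-(4-methylpent-3-en-1-yl)furan-2(5H)-one
Conditions: TBAF/AcOH (1:1, 4 equiv), THF, 0 °C → rt; then PPTS (cat.), CH2Cl2, rt if hydroxy ester remains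
Reagents that add atoms: none
Why: Buffered fluoride removes both silyl groups and the freed γ-hydroxyl lactonizes onto the Z-ester (EtOH lost); the buffer avoids base epimerization of the butenolide γ-centre.

## Compound list

1 | 2-methylbenzene-1,4-diol | Cc1cc(O)ccc1O | starting material
2 | 2-methyl-4-[(triisopropylsilyl)oxy]phenol | Cc1cc(O[Si](C(C)C)(C(C)C)C(C)C)ccc1O | intermediate
3 | 2-hydroxy-3-methyl-5-[(triisopropylsilyl)oxy]benzaldehyde | Cc1cc(O[Si](C(C)C)(C(C)C)C(C)C)cc(C=O)c1O | intermediate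
4 | 2-ethenyl-6-methyl-4-[(triisopropylsilyl)oxy]phenol | Cc1cc(O[Si](C(C)C)(C(C)C)C(C)C)cc(C=C)c1O | intermediate
5 | geraniol | CC(C)=CCC/C(C)=C/CO | starting material
6 | geranyl methyl carbonate | CC(C)=CCC/C(C)=C/COC(=O)OC | intermediate
7 | (2E,6E)-8-hydroxy-3,7-dimethylocta-2,6-dien-1-yl methyl carbonate | OC/C(C)=C/CC/C(C)=C/COC(=O)OC | intermediate
8 | (2E,6S)-6-{2-ethenyl-6-methyl-4-[(triisopropylsilyl)oxy]phenoxy}-2,6-dimethylocta-2,7-dien-1-ol | OC/C(C)=C/CC[C@@](C)(C=C)Oc1c(C)cc(O[Si](C(C)C)(C(C)C)C(C)C)cc1C=C | intermediate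
9 | (2E)-5-{(2S)-2,8-dimethyl-6-[(triisopropylsilyl)oxy]-2H-chromen-2-yl}-2-methylpent-2-en-1-ol | OC/C(C)=C/CC[C@@]1(C)C=Cc2cc(O[Si](C(C)C)(C(C)C)C(C)C)cc(C)c2O1 | intermediate
10 | (2S)-2-[(3E)-5-bromo-4-methylpent-3-en-1-yl]-2,8-dimethyl-6-[(triisopropylsilyl)oxy]-2H-chromene | BrC/C(C)=C/CC[C@@]1(C)C=Cc2cc(O[Si](C(C)C)(C(C)C)C(C)C)cc(C)c2O1 | intermediate
11 | (S)-4-benzyl-1,3-oxazolidin-2-one | O=C1N[C@@H](Cc2ccccc2)CO1 | starting material
12 | 2-[(tert-butyldimethylsilyl)oxy]acetic acid | CC(C)(C)[Si](C)(C)OCC(=O)O | starting material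
13 | (S)-4-benzyl-3-{2-[(tert-butyldimethylsilyl)oxy]acetyl}-1,3-oxazolidin-2-one | CC(C)(C)[Si](C)(C)OCC(=O)N1[C@@H](Cc2ccccc2)COC1=O | intermediate
14 | (4S)-4-benzyl-3-[(2R,4E)-2-(TBSO)-7-{(2S)-2,8-dimethyl-6-(TIPSO)-2H-chromen-2-yl}-4-methylhept-4-enoyl]-1,3-oxazolidin-2-one | CC(C)(C)[Si](C)(C)O[C@H](C/C(C)=C/CC[C@@]1(C)C=Cc2cc(O[Si](C(C)C)(C(C)C)C(C)C)cc(C)c2O1)C(=O)N1[C@@H](Cc2ccccc2)COC1=O | intermediate
15 | (2R,4E)-2-(TBSO)-7-{(2S)-2,8-dimethyl-6-(TIPSO)-2H-chromen-2-yl}-4-methylhept-4-en-1-ol | CC(C)(C)[Si](C)(C)O[C@H](C/C(C)=C/CC[C@@]1(C)C=Cc2cc(O[Si](C(C)C)(C(C)C)C(C)C)cc(C)c2O1)CO | intermediate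
16 | (2R,4E)-2-(TBSO)-7-{(2S)-2,8-dimethyl-6-(TIPSO)-2H-chromen-2-yl}-4-methylhept-4-enal | CC(C)(C)[Si](C)(C)O[C@H](C/C(C)=C/CC[C@@]1(C)C=Cc2cc(O[Si](C(C)C)(C(C)C)C(C)C)cc(C)c2O1)C=O | intermediate
17 | ethyl 2-(diphenoxyphosphoryl)acetate | CCOC(=O)CP(=O)(Oc1ccccc1)Oc1ccccc1 | starting material
18 | 5-bromo-2-methylpent-2-ene | CC(C)=CCCBr | starting material
19 | ethyl 2-(diphenoxyphosphoryl)-6-methylhept-5-enoate | CCOC(=O)C(CCC=C(C)C)P(=O)(Oc1ccccc1)Oc1ccccc1 | intermediate
20 | ethyl (2Z,4R,6E)-4-(TBSO)-9-{(2S)-2,8-dimethyl-6-(TIPSO)-2H-chromen-2-yl}-6-methyl-2-(4-methylpent-3-en-1-yl)nona-2,6-dienoate | CCOC(=O)/C(CCC=C(C)C)=C\[C@H](O[Si](C)(C)C(C)(C)C)C/C(C)=C/CC[C@@]1(C)C=Cc2cc(O[Si](C(C)C)(C(C)C)C(C)C)cc(C)c2O1 | intermediate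
21 | tuberatolide B, (5R)-5-{(2E)-5-[(2S)-6-hydroxy-2,8-dimethyl-2H-chromen-2-yl]-2-methylpent-2-en-1-yl}-3-(4-methylpent-3-en-1-yl)furan-2(5H)-one | CC(C)=CCCC1=C[C@@H](C/C(C)=C/CC[C@@]2(C)C=Cc3cc(O)cc(C)c3O2)OC1=O | target

## Totals and risks

Total steps: 15.
Longest linear sequence: 11 steps (1, 2, 3, 6, 7, 8, 10, 11, 12, 14, 15) from 2-methylbenzene-1,4-diol.

Steps most likely to fail:

1. **Step 6 (Pd-AAA).** The phenol is substituted at both ortho positions, so the branched/linear ratio and the ee are uncertain. Low ee would carry through as the C2-epimer of the target, which would need chiral SFC at 9.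
   Fallback: set the carbinol by reagent control instead. Geraniol → Sharpless epoxidation (L-(+)-DET) → epoxy chloride → n-BuLi gives (S)-3,7-dimethyloct-6-en-1-yn-3-ol. Sonogashira coupling to an o-bromo-iodoarene, Lindlar reduction and intramolecular Pd-catalysed aryl C–O coupling then give the chromene without ever breaking the carbinol C–O bond.

2. **Step 7 (RCM).** The vinyl group could instead close onto the trisubstituted alkene (cyclopentene formation), or the substrate could oligomerize.
   Fallback: run the AAA and RCM on a chain with no trisubstituted olefin, using the carbonate of (E)-6,6-dimethoxy-3-methylhex-2-en-1-ol. After ring closure, unmask the aldehyde and install the E-olefin by Wittig with Ph3P=C(CH3)CO2Et, then DIBAL, to reach 9.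

3. **Step 10 (glycolate alkylation).** The enolate is thermally labile, the electrophile is the valuable partner, and a silyl-protected glycolate is less proven than benzyl or PMB.
   Fallback: set the C–O centre by organocatalysis. Homologate 10 with the lithium enolate of tert-butyl acetate, reduce with DIBAL to the aldehyde, then run L-proline/nitrosobenzene α-aminoxylation with in situ Z-HWE using 19. N–O cleavage and lactonization give the butenolide.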